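**Plan**
1. Retrosynthetic cuts, in order: the six O-protecting groups; then, together, the two bonds that tie ring A to ring C of the flavanone (O1–C8a and C4–C4a); then the C6–C8'' biaryl bond; the lactone partner goes back to a β-keto ester.
2. Enabling feature: O1 and C4 sit on the adjacent ring A carbons C8a and C4a, C4a lies next to the oxygenated C5, and O1–C2–C3–C4 is a 3-oxy-acyl unit. A C4a≡C8a aryne (a 3-alkoxyaryne) can therefore take up the O–acyl σ bond of a β-lactone, a four-membered ring that is not in the target and is cleaved as ring C forms.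
3. Forward: the phloroglucinol ring A is silylated next to a carbamate, joined at C6 to preformed 8-iodo-tri-O-benzylapigenin (Negishi) and turned into the ortho-silyl triflate; ring C is made last by ring expansion of the lactone; acid and then hydrogenolysis free the phenols.
4. Stereochemistry: C2 (S) is set by Noyori hydrogenation of the β-keto ester, kept by a lactonisation that does not break the C–O bond, and carried through the key step untouched.

Key step: step 15

Remark: the target SMILES defines only C2; the fourfold ortho-substituted biaryl axis is left open, so the biaryl intermediates are racemic about that axis and the flavanones are carried as both axial isomers with (2S) fixed.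

**Step 1**
Reactants: 1 phloroglucinol
Product: 2 3,5-bis(methoxymethoxy)phenol
Conditions: MOMCl (2.1 equiv), i-Pr2NEt, DMF, 0 °C → rt; chromatography (mono- and tris-ethers recycled)
Reagents that add atoms: chloromethyl methyl ether (3), COCCl
Why: Williamson-type O-alkylation of the threefold-symmetric triol with two equivalents of the chloromethyl ether should give the bis-ether as the main component of a statistical mixture that silica separates by polarity.

**Step 2**
Reactants: 2 3,5-bis(methoxymethoxy)phenol
Product: 4 3,5-bis(methoxymethoxy)phenyl N,N-diethylcarbamate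
Conditions: Et2NCOCl, K2CO3, MeCN, reflux
Reagents that add atoms: N,N-diethylcarbamoyl chloride (5), CCN(CC)C(=O)Cl
Why: O-carbamoylation of the single free phenol installs the strongest oxygen-based director for ortho-metalation.

**Step 3**
Reactants: 4 3,5-bis(methoxymethoxy)phenyl N,N-diethylcarbamate
Product: 7 3,5-bis(methoxymethoxy)-2-(trimethylsilyl)phenyl N,N-diethylcarbamate, via aryllithium 6 (not isolated)
Conditions: s-BuLi, TMEDA, THF, −78 °C; then TMSCl, −78 °C → rt
Reagents that add atoms: chlorotrimethylsilane (8), C[Si](C)(C)Cl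
Why: Snieckus directed ortho-metalation, in which the carbamate reinforced by the neighbouring acetal ether should direct s-BuLi to the carbon between them, and silylation below the temperature of the anionic Fries shift traps the aryllithium.

**Step 4**
Reactants: 7 3,5-bis(methoxymethoxy)-2-(trimethylsilyl)phenyl N,N-diethylcarbamate
Product: 9 3,5-bis(methoxymethoxy)-2-(trimethylsilyl)phenol
Conditions: LiAlH4 (excess), THF, 0 °C → rt; aq. potassium sodium tartrate work-up
Reagents that add atoms: none
Why: hydride reduction of the aryl carbamate (acyl substitution with the phenoxide as leaving group) frees the phenol, while the acetals and the aryl–silicon bond are inert to LiAlH4 and the non-acidic work-up avoids protodesilylation.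

**Step 5**
Reactants: 9 3,5-bis(methoxymethoxy)-2-(trimethylsilyl)phenol
Product: 10 [3,5-bis(methoxymethoxy)-2-(trimethylsilyl)phenoxy]tri(propan-2-yl)silane
Conditions: TIPSCl, imidazole, DMAP (cat.), DMF, 50 °C
Reagents that add atoms: chlorotri(propan-2-yl)silane (11), CC(C)[Si](Cl)(C(C)C)C(C)C
Why: O-silylation with a bulky triisopropylsilyl group, which does not direct metalation and shields the position next to it, prepares the ring for metalation between the two acetal ethers.

**Step 6**
Reactants: 12 apigenin
Product: 13 5,7-bis(benzyloxy)-2-[4-(benzyloxy)phenyl]-4H-chromen-4-one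
Conditions: BnBr (excess), K2CO3, n-Bu4NI (cat.), DMF, 70 °C
Reagents that add atoms: benzyl bromide (14), BrCc1ccccc1
Why: exhaustive Williamson benzylation, in which the chelated 5-OH reacts last and therefore needs excess bromide, iodide catalysis and warming.

**Step 7**
Reactants: 13 5,7-bis(benzyloxy)-2-[4-(benzyloxy)phenyl]-4H-chromen-4-one
Product: 15 5,7-bis(benzyloxy)-2-[4-(benzyloxy)phenyl]-8-iodo-4H-chromen-4-one
Conditions: NIS, TFA (cat.), MeCN–CH2Cl2, 0 °C → rt, dark
Reagents that add atoms: N-iodosuccinimide (16), O=C1CCC(=O)N1I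
Why: electrophilic aromatic iodination should occur at C8, which is para to the 5-benzyloxy group, ortho to the 7-benzyloxy group and less hindered than C6, the site that reacts in fully O-alkylated 5,7-dioxygenated flavones.

**Step 8**
Reactants: 10 [3,5-bis(methoxymethoxy)-2-(trimethylsilyl)phenoxy]tri(propan-2-yl)silane; 15 5,7-bis(benzyloxy)-2-[4-(benzyloxy)phenyl]-8-iodo-4H-chromen-4-one
Product: 19 5,7-bis(benzyloxy)-2-[4-(benzyloxy)phenyl]-8-[2,6-bis(methoxymethoxy)-4-{[tri(propan-2-yl)silyl]oxy}-3-(trimethylsilyl)phenyl]-4H-chromen-4-one, via aryllithium 17 (not isolated), via arylzinc chloride 18 (not isolated)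
Conditions: 10, n-BuLi, THF, 0 °C; ZnCl2, 0 °C → rt; then 15, Pd2(dba)3 (cat.), RuPhos, THF–NMP, 70 °C
Reagents that add atoms: none
Why: directed ortho-metalation between the two acetal ethers, transmetalation to zinc and Negishi coupling with a zerovalent palladium/dialkylbiarylphosphine catalyst of the kind that forms tetra-ortho-substituted biaryls should join the rings, the arylzinc tolerating the pyranone carbonyl.

**Step 9**
Reactants: 19 the silyl ether from step 8
Product: 20 5,7-bis(benzyloxy)-2-[4-(benzyloxy)phenyl]-8-[4-hydroxy-2,6-bis(methoxymethoxy)-3-(trimethylsilyl)phenyl]-4H-chromen-4-one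
Conditions: TBAF, AcOH, THF, 0 °C → rt
Reagents that add atoms: none
Why: buffered fluoride cleaves the aryl O–Si bond, while the aryl–SiMe3 bond, not yet flanked by a leaving group, should stay intact.

**Step 10**
Reactants: 20 the phenol from step 9
Product: 21 4-{5,7-bis(benzyloxy)-2-[4-(benzyloxy)phenyl]-4-oxo-4H-chromen-8-yl}-3,5-bis(methoxymethoxy)-2-(trimethylsilyl)phenyl trifluoromethanesulfonate
Conditions: PhNTf2, DBU, MeCN, rt → 40 °C
Reagents that add atoms: N-phenylbis(trifluoromethanesulfonimide) (22), O=S(=O)(N(c1ccccc1)S(=O)(=O)C(F)(F)F)C(F)(F)F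
Why: O-sulfonylation of the phenoxide with the mild triflyl donor gives the ortho-silyl aryl triflate (Kobayashi aryne precursor) without attack on the pyranone carbonyl.

**Step 11**
Reactants: 23 1-[4-(benzyloxy)phenyl]ethan-1-one
Product: 24 ethyl 3-[4-(benzyloxy)phenyl]-3-oxopropanoate
Conditions: NaH, (EtO)2CO, THF, reflux; AcOH quench
Reagents that add atoms: diethyl carbonate (25), CCOC(=O)OCC
Why: crossed Claisen condensation of the ketone enolate with the carbonate is driven by deprotonation of the β-keto ester formed.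

**Step 12**
Reactants: 24 ethyl 3-[4-(benzyloxy)phenyl]-3-oxopropanoate
Product: 26 ethyl (3S)-3-[4-(benzyloxy)phenyl]-3-hydroxypropanoate
Conditions: H2 (50 bar), RuCl2[(R)-BINAP] (cat.), EtOH, 50 °C
Reagents that add atoms: none
Why: Noyori asymmetric hydrogenation of a β-keto ester, in which the chelating ester and the (R)-BINAP ligand should deliver hydride to the face that gives the (S)-benzylic alcohol (the sense established for aryl β-keto esters), and the ruthenium catalyst does not cleave benzyl ethers.

**Step 13**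
Reactants: 26 ethyl (3S)-3-[4-(benzyloxy)phenyl]-3-hydroxypropanoate
Product: 27 (3S)-3-[4-(benzyloxy)phenyl]-3-hydroxypropanoic acid
Conditions: LiOH, THF–H2O, 0 °C; then cold 1 M HCl to pH 3
Reagents that add atoms: lithium hydroxide (28), [Li+].[OH-]
Why: saponification at 0 °C, where retro-aldol cleavage and dehydration are slow, leaves the stereocenter untouched, and the acid can be crystallised to raise its enantiomeric purity.

**Step 14**
Reactants: 27 (3S)-3-[4-(benzyloxy)phenyl]-3-hydroxypropanoic acid
Product: 29 (4S)-4-[4-(benzyloxy)phenyl]oxetan-2-one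
Conditions: PhSO2Cl, pyridine, 0–4 °C; cold neutral work-up, used without chromatography on acidic silica
Reagents that add atoms: none
Why: Adam-type β-lactonisation activates the carboxyl group as the mixed sulfonic anhydride and the hydroxyl oxygen closes the ring (4-exo-trig), so the C–O bond at the stereocenter is not broken and (S) is retained.

**Step 15**
Reactants: 21 the ortho-silyl aryl triflate from step 10; 29 (4S)-4-[4-(benzyloxy)phenyl]oxetan-2-one
Product: 31 (2S)-6-{5,7-bis(benzyloxy)-2-[4-(benzyloxy)phenyl]-4-oxo-4H-chromen-8-yl}-2-[4-(benzyloxy)phenyl]-5,7-bis(methoxymethoxy)-2,3-dihydro-4H-chromen-4-one, via aryne 30 (not isolated)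
Conditions: 29 (3 equiv), CsF (3 equiv), MeCN, 0 °C → rt, 21 added slowly
Reagents that add atoms: none
Why: Proposed new method: fluoride-induced 1,2-elimination of 21 gives aryne 30, whose distortion by the neighbouring 5-methoxymethoxy group makes the carbon meta to that oxygen (the future C8a) the electrophilic end; the ring oxygen of the strained lactone 29 adds there, the aryl carbanion formed next to the alkoxy group (the future C4a) attacks the acyl carbon of the resulting O-aryl oxetanonium ion and the acyl–O bond breaks, a net insertion of the aryne into the C(acyl)–O σ bond. The closest known reaction types are the aryne σ-insertions into N–C(=O) bonds of amides and cyclic ureas (ring expansion) and the C–O insertion of arynes into carboxylic acids that gives ortho-hydroxyaryl ketones. Ring C is closed as a two-atom ring expansion of the four-membered lactone to the six-membered pyranone, the acyl shift passing through a four-centre (4-exo-trig) attack of the carbanion on the exocyclic carbonyl and being driven by release of the β-lactone strain. No stereocenter is created: C2 is carried over unchanged from 29 because no bond to it is made or broken, and weakly basic fluoride at room temperature should not open the flavanone to the chalcone. The step needs regioselectivity (O to C8a, acyl to C4a), secured by the polarisation of the 3-alkoxyaryne, and chemoselectivity for the lactone ring oxygen over the carbonyl oxygen, favoured by the reduced ester resonance of the β-lactone and by excess 29; attack through the carbonyl oxygen is the main hazard because it could give the same skeleton with loss of configuration.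

**Step 16**
Reactants: 31 the protected flavanone–flavone from step 15
Product: 32 (2S)-6-{5,7-bis(benzyloxy)-2-[4-(benzyloxy)phenyl]-4-oxo-4H-chromen-8-yl}-2-[4-(benzyloxy)phenyl]-5,7-dihydroxy-2,3-dihydro-4H-chromen-4-one
Conditions: HCl (1.25 M in MeOH), CH2Cl2–MeOH, rt → 35 °C
Reagents that add atoms: none
Why: acid-catalysed acetal methanolysis removes both methoxymethyl ethers (the one next to the carbonyl fastest), while benzyl ethers survive and flavanones are configurationally stable in dilute acid.

**Step 17**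
Reactants: 32 the 5,7-diol from step 16
Product: 33 (2S)-6-[5,7-dihydroxy-2-(4-hydroxyphenyl)-4-oxo-4H-chromen-8-yl]-5,7-dihydroxy-2-(4-hydroxyphenyl)-2,3-dihydro-4H-chromen-4-one (target)
Conditions: H2 (1 atm), 10% Pd/C, EtOAc–MeOH, rt; stopped at complete debenzylation
Reagents that add atoms: none
Why: hydrogenolysis of the four benzyl ethers under neutral conditions cannot epimerise C2, and the chelated aryl ketone and the pyranone double bond should be reduced far more slowly than O-benzyl groups are cleaved.

**Compound list**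
1 | phloroglucinol | Oc1cc(O)cc(O)c1 | starting material
2 | 3,5-bis(methoxymethoxy)phenol | COCOc1cc(O)cc(OCOC)c1 | intermediate
3 | chloromethyl methyl ether | COCCl | starting material
4 | 3,5-bis(methoxymethoxy)phenyl N,N-diethylcarbamate | CCN(CC)C(=O)Oc1cc(OCOC)cc(OCOC)c1 | intermediate
5 | N,N-diethylcarbamoyl chloride | CCN(CC)C(=O)Cl | starting material
6 | 2-lithio derivative of 4 (aryllithium) | CCN(CC)C(=O)Oc1cc(OCOC)cc(OCOC)c1[Li] | intermediate
7 | 3,5-bis(methoxymethoxy)-2-(trimethylsilyl)phenyl N,N-diethylcarbamate | CCN(CC)C(=O)Oc1cc(OCOC)cc(OCOC)c1[Si](C)(C)C | intermediate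
8 | chlorotrimethylsilane | C[Si](C)(C)Cl | starting material
9 | 3,5-bis(methoxymethoxy)-2-(trimethylsilyl)phenol | COCOc1cc(O)c([Si](C)(C)C)c(OCOC)c1 | intermediate
10 | [3,5-bis(methoxymethoxy)-2-(trimethylsilyl)phenoxy]tri(propan-2-yl)silane | COCOc1cc(O[Si](C(C)C)(C(C)C)C(C)C)c([Si](C)(C)C)c(OCOC)c1 | intermediate
11 | chlorotri(propan-2-yl)silane | CC(C)[Si](Cl)(C(C)C)C(C)C | starting material
12 | apigenin | O=c1cc(-c2ccc(O)cc2)oc2cc(O)cc(O)c12 | starting material
13 | 5,7-bis(benzyloxy)-2-[4-(benzyloxy)phenyl]-4H-chromen-4-one | O=c1cc(-c2ccc(OCc3ccccc3)cc2)oc2cc(OCc3ccccc3)cc(OCc3ccccc3)c12 | intermediate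
14 | benzyl bromide | BrCc1ccccc1 | starting material
15 | 5,7-bis(benzyloxy)-2-[4-(benzyloxy)phenyl]-8-iodo-4H-chromen-4-one | O=c1cc(-c2ccc(OCc3ccccc3)cc2)oc2c(I)c(OCc3ccccc3)cc(OCc3ccccc3)c12 | intermediate
16 | N-iodosuccinimide | O=C1CCC(=O)N1I | starting material
17 | 4-lithio derivative of 10 (aryllithium) | COCOc1cc(O[Si](C(C)C)(C(C)C)C(C)C)c([Si](C)(C)C)c(OCOC)c1[Li] | intermediate
18 | arylzinc chloride from 17 | COCOc1cc(O[Si](C(C)C)(C(C)C)C(C)C)c([Si](C)(C)C)c(OCOC)c1[Zn]Cl | intermediate
19 | 5,7-bis(benzyloxy)-2-[4-(benzyloxy)phenyl]-8-[2,6-bis(methoxymethoxy)-4-{[tri(propan-2-yl)silyl]oxy}-3-(trimethylsilyl)phenyl]-4H-chromen-4-one | COCOc1cc(O[Si](C(C)C)(C(C)C)C(C)C)c([Si](C)(C)C)c(OCOC)c1-c1c(OCc2ccccc2)cc(OCc2ccccc2)c2c(=O)cc(-c3ccc(OCc4ccccc4)cc3)oc12 | intermediate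
20 | 5,7-bis(benzyloxy)-2-[4-(benzyloxy)phenyl]-8-[4-hydroxy-2,6-bis(methoxymethoxy)-3-(trimethylsilyl)phenyl]-4H-chromen-4-one | COCOc1cc(O)c([Si](C)(C)C)c(OCOC)c1-c1c(OCc2ccccc2)cc(OCc2ccccc2)c2c(=O)cc(-c3ccc(OCc4ccccc4)cc3)oc12 | intermediate
21 | 4-{5,7-bis(benzyloxy)-2-[4-(benzyloxy)phenyl]-4-oxo-4H-chromen-8-yl}-3,5-bis(methoxymethoxy)-2-(trimethylsilyl)phenyl trifluoromethanesulfonate | COCOc1cc(OS(=O)(=O)C(F)(F)F)c([Si](C)(C)C)c(OCOC)c1-c1c(OCc2ccccc2)cc(OCc2ccccc2)c2c(=O)cc(-c3ccc(OCc4ccccc4)cc3)oc12 | intermediate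
22 | N-phenylbis(trifluoromethanesulfonimide) | O=S(=O)(N(c1ccccc1)S(=O)(=O)C(F)(F)F)C(F)(F)F | starting material
23 | 1-[4-(benzyloxy)phenyl]ethan-1-one | CC(=O)c1ccc(OCc2ccccc2)cc1 | starting material
24 | ethyl 3-[4-(benzyloxy)phenyl]-3-oxopropanoate | CCOC(=O)CC(=O)c1ccc(OCc2ccccc2)cc1 | intermediate
25 | diethyl carbonate | CCOC(=O)OCC | starting material
26 | ethyl (3S)-3-[4-(benzyloxy)phenyl]-3-hydroxypropanoate | CCOC(=O)C[C@@H](c1ccc(OCc2ccccc2)cc1)O | intermediate
27 | (3S)-3-[4-(benzyloxy)phenyl]-3-hydroxypropanoic acid | OC(=O)C[C@@H](c1ccc(OCc2ccccc2)cc1)O | intermediate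
28 | lithium hydroxide | [Li+].[OH-] | starting material
29 | (4S)-4-[4-(benzyloxy)phenyl]oxetan-2-one | O=C1C[C@@H](c2ccc(OCc3ccccc3)cc2)O1 | intermediate
30 | aryne from 21: 1,2-didehydro-3,5-bis(methoxymethoxy)benzene carrying the tri-O-benzylflavon-8-yl group at C4 | COCOC1=C(-c2c(OCc3ccccc3)cc(OCc3ccccc3)c3c(=O)cc(-c4ccc(OCc5ccccc5)cc4)oc23)C(OCOC)=CC#C1 | intermediate
31 | (2S)-6-{5,7-bis(benzyloxy)-2-[4-(benzyloxy)phenyl]-4-oxo-4H-chromen-8-yl}-2-[4-(benzyloxy)phenyl]-5,7-bis(methoxymethoxy)-2,3-dihydro-4H-chromen-4-one | O=C1C[C@@H](c2ccc(OCc3ccccc3)cc2)Oc2cc(OCOC)c(-c3c(OCc4ccccc4)cc(OCc4ccccc4)c4c(=O)cc(-c5ccc(OCc6ccccc6)cc5)oc34)c(OCOC)c21 | intermediate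
32 | (2S)-6-{5,7-bis(benzyloxy)-2-[4-(benzyloxy)phenyl]-4-oxo-4H-chromen-8-yl}-2-[4-(benzyloxy)phenyl]-5,7-dihydroxy-2,3-dihydro-4H-chromen-4-one | O=C1C[C@@H](c2ccc(OCc3ccccc3)cc2)Oc2cc(O)c(-c3c(OCc4ccccc4)cc(OCc4ccccc4)c4c(=O)cc(-c5ccc(OCc6ccccc6)cc5)oc34)c(O)c21 | intermediate
33 | (2S)-6-[5,7-dihydroxy-2-(4-hydroxyphenyl)-4-oxo-4H-chromen-8-yl]-5,7-dihydroxy-2-(4-hydroxyphenyl)-2,3-dihydro-4H-chromen-4-one | O=C1C[C@@H](c2ccc(O)cc2)Oc2cc(O)c(-c3c(O)cc(O)c4c(=O)cc(-c5ccc(O)cc5)oc34)c(O)c21 | target

**Step count**
Total: 17 steps. Longest linear sequence: 11 steps (steps 1–5, 8–10, 15–17).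

**Steps most likely to fail**

Step 15. The lactone oxygen may be too weak a nucleophile, so that the aryne is consumed by other pathways. Attack through the carbonyl oxygen, followed by ionisation at the benzylic carbon, would erode the configuration at C2. Fluoride may also open the flavanone ring by elimination.
Fallback (known chemistry), setting out from 21: the aryne is generated in the presence of commercial (E)-3-[4-(benzyloxy)phenyl]prop-2-enoic acid (CsF in excess, THF, 125 °C, sealed vessel). The known C–O insertion of arynes into carboxylic acids places the carboxylate oxygen on C8a and the acyl group on C4a. This gives the ortho-hydroxy chalcone (E)-1-[2-hydroxy-4,6-bis(methoxymethoxy)-5-(tri-O-benzylflavon-8-yl)phenyl]-3-[4-(benzyloxy)phenyl]prop-2-en-1-one F1. F1 closes by oxa-Michael addition, in the same pot or on warming with NaOAc in EtOH, to the flavanone with both configurations at C2, 6-{5,7-bis(benzyloxy)-2-[4-(benzyloxy)phenyl]-4-oxo-4H-chromen-8-yl}-2-[4-(benzyloxy)phenyl]-5,7-bis(methoxymethoxy)-2,3-dihydro-4H-chromen-4-one F2. Preparative chromatography on a chiral stationary phase separates the (2S) isomers, and the (2R) material is re-equilibrated with base through F1 and recycled. The route is rejoined at 31.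

Step 8. Transmetalation and reductive elimination at a fourfold ortho-substituted axis may be slow, so that protodemetalation of the electron-rich arylzinc wins.
Fallback, setting out from 10 and 15, with the polarity reversed so that the metal sits on the less electron-rich partner: 10 is metalated as before and quenched with I2 to give [4-iodo-3,5-bis(methoxymethoxy)-2-(trimethylsilyl)phenoxy]tri(propan-2-yl)silane F3. Miyaura borylation of 15 (B2pin2, PdCl2(dppf), KOAc, dioxane, 90 °C) gives 5,7-bis(benzyloxy)-2-[4-(benzyloxy)phenyl]-8-(4,4,5,5-tetramethyl-1,3,2-dioxaborolan-2-yl)-4H-chromen-4-one F4. Suzuki–Miyaura coupling of F3 with F4 (Pd(OAc)2, SPhos, K3PO4, toluene–H2O, 100 °C) rejoins the route at 19.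

Step 3. Metalation may occur between the two acetal ethers instead of next to the carbamate, or the carbamoyl group may migrate (anionic Fries shift) before silylation.
Fallback, setting out from 2 and bypassing 4 and 7: amine-mediated ortho-bromination of the free phenol (NBS, i-Pr2NH cat., CH2Cl2, −78 → 0 °C; both ortho positions are equivalent) gives 2-bromo-3,5-bis(methoxymethoxy)phenol F5. O-silylation (hexamethyldisilazane, THF, reflux) gives [2-bromo-3,5-bis(methoxymethoxy)phenoxy]trimethylsilane F6. Bromine–lithium exchange (n-BuLi, THF, −78 °C) triggers the retro-Brook 1,3 O→C silyl shift, and aqueous work-up rejoins the route at 9.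

**Further compounds**
F1 | step 15 | (E)-1-[2-hydroxy-4,6-bis(methoxymethoxy)-5-(tri-O-benzylflavon-8-yl)phenyl]-3-[4-(benzyloxy)phenyl]prop-2-en-1-one | O=C(/C=C/c1ccc(OCc2ccccc2)cc1)c1c(O)cc(OCOC)c(-c2c(OCc3ccccc3)cc(OCc3ccccc3)c3c(=O)cc(-c4ccc(OCc5ccccc5)cc4)oc23)c1OCOC
F2 | step 15 | 6-{5,7-bis(benzyloxy)-2-[4-(benzyloxy)phenyl]-4-oxo-4H-chromen-8-yl}-2-[4-(benzyloxy)phenyl]-5,7-bis(methoxymethoxy)-2,3-dihydro-4H-chromen-4-one, both configurations at C2 | O=C1CC(c2ccc(OCc3ccccc3)cc2)Oc2cc(OCOC)c(-c3c(OCc4ccccc4)cc(OCc4ccccc4)c4c(=O)cc(-c5ccc(OCc6ccccc6)cc5)oc34)c(OCOC)c21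
F3 | step 8 | [4-iodo-3,5-bis(methoxymethoxy)-2-(trimethylsilyl)phenoxy]tri(propan-2-yl)silane | COCOc1cc(O[Si](C(C)C)(C(C)C)C(C)C)c([Si](C)(C)C)c(OCOC)c1I
F4 | step 8 | 5,7-bis(benzyloxy)-2-[4-(benzyloxy)phenyl]-8-(4,4,5,5-tetramethyl-1,3,2-dioxaborolan-2-yl)-4H-chromen-4-one | O=c1cc(-c2ccc(OCc3ccccc3)cc2)oc2c(B3OC(C)(C)C(C)(C)O3)c(OCc3ccccc3)cc(OCc3ccccc3)c12
F5 | step 3 | 2-bromo-3,5-bis(methoxymethoxy)phenol | COCOc1cc(O)c(Br)c(OCOC)c1
F6 | step 3 | [2-bromo-3,5-bis(methoxymethoxy)phenoxy]trimethylsilane | COCOc1cc(O[Si](C)(C)C)c(Br)c(OCOC)c1
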